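- Keep the books on the solid substrate: in a closed flask of constant volume, each mole charged stands in some form at every hour, and the readings show two of those entries, first product and double product.

| setting | delta | zeta | maple | alder | oak |
|---|---|---|---|---|---|
| solid substrate | 0.050 M | 0.050 M | 0.050 M | 0.050 M | 0.050 M |
| partner | 0.049 M | 0.18 M | 0.0400 M | 0.0500 M | 0.125 M |
| remark | run made earlier | run made earlier |  |  |  |
| time |  |  | 12 h | 12 h | 12 h |

| run | time / h | double product / % | first product / % |
|---|---|---|---|
| delta | 0.833 | 0 | 0.4 |
| delta | 2.00 | 0 | 0.3 |
| delta | 4.00 | 0.5 | 1.0 |
| delta | 6.00 | 0.3 | 0.7 |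
| zeta | 0.833 | 0.3 | 0.7 |
| zeta | 2.00 | 0.6 | 1.1 |
| zeta | 4.00 | 2.9 | 1.7 |
| zeta | 6.00 | 4.8 | 2.0 |

(each reading ± 0.3 percentage points)

- as a solid, counted per litre of solution: solid substrate
- the numbers in the tables scatter by 0.3 percentage points (one standard deviation)
- at the start none of the solid substrate is in solution

- final double product, as a percentage of the solid substrate charged, for each flask in turn (maple, alder, oak)

- Open the ledger on zeta at 6.00 h: first product 2.0% and double product 4.8% leave 93.2% of the charge outside these entries.
- Post the partner: counting double product twice, these two entries bind 3.22% of the zeta partner charge, so on these entries take partner as charged, as an approximation, and define the exposure E as charged partner concentration times hours.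
- Mark the crossing in zeta: double product reads 0.6% against 1.1% of first product at 2.00 h, but 2.9% against 1.7% at 4.00 h.
- Follow the entries past that crossing: from 2.00 h to 6.00 h zeta double product gains 4.2 percentage points, more than the 0.9 points of first product.
- Define the exposure yield y, the fraction of the charge gained as double product per unit of exposure, as 0.0583 M⁻¹ h⁻¹, a reading that carries the scatter.
- Run the zeta line back to zero double product: the onset exposure E0, an induction period counted in exposure, reads 0.257 M·h, so at this charge of solid substrate write double product as y(E − E0).
- Test it on delta at 6.00 h: the line gives 0.215% and the reading is 0.3%, within the scatter. At 4.00 h the delta exposure of 0.196 M·h lies below E0, yet the reading is 0.5%, so the line is rough near its onset.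
- Commit my own reckoning at 12 h: maple 1.30%, alder 2.00%, oak 7.25%.
- Set beside these the forecast of 1.3%, 1.9% and 6.9%, lower than mine at alder and at oak, grounded on the view that “only the small saturated amount of dissolved substrate reacts”.
- Read the flasks: maple gives 1.15%, alder 1.71% and oak 7.39%.

    starting material + partner → other mono adduct (k = 0.0390 M⁻¹ min⁻¹)
    solid substrate ⇌ starting material, rate k2*(cs2 - [starting material]) while solid is left; crystals form when [starting material] > cs2 (solubility = 3.00 mM, k = 0.0130 min⁻¹)
    partner + other mono adduct → double product (k = 0.00460 M⁻¹ min⁻¹)
    starting material + partner ⇌ first product (K = 3.90 M⁻¹, k = 0.0820 M⁻¹ min⁻¹)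
    partner + first product → double product (k = 0.0540 M⁻¹ min⁻¹)

- Run the line once more: oak at 6.00 h holds 2.86% double product against 2.87% from the line, and alder at 12.0 h holds 1.71% against 2.00%. In oak, solid substrate fell from 86.9% to 77.3% between 6.00 h and 12.0 h, while starting material went from 3.88% to 4.01% and first product stood at 1.37% and 1.36%. Over those hours, with partner at 89.6% of its charge at the end, other mono adduct rose from 5.02% to 9.97% and double product reached 7.39%.

Readings and results stem from a simulated flask on assumed constants; scatter was added.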